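**Retrosynthetic overview**

1. Target 18 ⇐ tris-MOM flavanone 17 ⇐ aryl cinnamate 15. In one flask the cinnamoyl group of 15 moves from O1 to C4a (photo-Fries, C4–C4a bond), and the freed O1 then adds to C2 under a chiral bifunctional thiourea (O1–C2 bond).
2. Enabling feature: ring A is a phloroglucinol ring whose O1 (on C8a) lies para to the prenylated C6 and between two equivalent ring CH carbons (C4a/C8). With O5 and O7 capped as MOM ethers, the acyl group can only land ortho to O1 and only O1 can close the pyranone, so the 6-prenyl and not the 8-prenyl chromanone must form.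
3. 15 ⇐ phenol 6 + cinnamic acid 14 (Steglich ester). 6 comes from phloroglucinol (bis-MOM, TIPS, ortho-lithiation/prenylation between the two OMOM groups, desilylation). 14 comes from isovanillin (O-allylation, Claisen shift to C2, MOM, cross-metathesis to prenyl, Doebner condensation).
4. Ring order: rings A and B are bought as aromatics; ring C is the only ring formed, in step 11, together with the C2 stereocentre.

Key step: step 11

Remark on the chemistry: flavanone numbering (O1, C2 … C8a, primed locants for ring B) is used throughout; in step 11 the pseudoenantiomer of the thiourea (quinidine- or quinine-derived) that gives the 2S series is the one to be used.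

Step 1
Reactants: 1 phloroglucinol (benzene-1,3,5-triol)
Product: 2 3,5-bis(methoxymethoxy)phenol
Conditions: MOMCl (2.0 equiv), i-Pr2NEt, DMF, 0 °C → rt; chromatography (mono-ether recycled)
Reagents that add atoms: chloromethyl methyl ether (MOMCl), COCCl
Why: Williamson-type O-alkylation of the phenoxide by MOMCl; because the three hydroxyls of 1 are equivalent, two equivalents of reagent should give the bis-ether as the main component of a statistical mixture that is separable on silica.

Step 2
Reactants: 2 3,5-bis(methoxymethoxy)phenol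
Product: 3 [3,5-bis(methoxymethoxy)phenoxy]triisopropylsilane
Conditions: TIPSCl, imidazole, DMF, rt
Reagents that add atoms: triisopropylsilyl chloride (TIPSCl), CC(C)[Si](Cl)(C(C)C)C(C)C
Why: Standard silylation of the remaining phenol gives a bulky, non-directing triisopropylsilyl ether that survives n-BuLi and can later be removed by fluoride without touching the MOM ethers.

Step 3
Reactants: 3 [3,5-bis(methoxymethoxy)phenoxy]triisopropylsilane
Product: 5 [3,5-bis(methoxymethoxy)-4-(3-methylbut-2-en-1-yl)phenoxy]triisopropylsilane, via aryllithium 4 (not isolated)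
Conditions: n-BuLi, THF, 0 °C; then prenyl bromide, −78 °C → rt
Reagents that add atoms: prenyl bromide (1-bromo-3-methylbut-2-ene), CC(C)=CCBr; n-butyllithium, [Li]CCCC (its lithium stays only in 4)
Why: Directed ortho-metalation: the ring CH between the two OMOM groups is the only position activated by two chelating directing groups, whereas the positions next to the bulky OTIPS group are shielded, and the aryllithium is then alkylated by prenyl bromide at its primary carbon (SN2).

Step 4
Reactants: 5 [3,5-bis(methoxymethoxy)-4-(3-methylbut-2-en-1-yl)phenoxy]triisopropylsilane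
Product: 6 3,5-bis(methoxymethoxy)-4-(3-methylbut-2-en-1-yl)phenol
Conditions: TBAF, AcOH, THF, 0 °C
Reagents that add atoms: none
Why: Fluoride-induced cleavage of the aryl silyl ether (desilylation) under acetic acid buffering frees only the phenol para to the prenyl group, the MOM ethers being stable to fluoride.

Step 5
Reactants: 7 isovanillin (3-hydroxy-4-methoxybenzaldehyde)
Product: 8 3-(allyloxy)-4-methoxybenzaldehyde
Conditions: allyl bromide, K2CO3, DMF, rt
Reagents that add atoms: allyl bromide, C=CCBr
Why: Williamson ether synthesis on the only phenol of isovanillin.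

Step 6
Reactants: 8 3-(allyloxy)-4-methoxybenzaldehyde
Product: 10 2-allyl-3-hydroxy-4-methoxybenzaldehyde, via ortho-dienone 9 (not isolated)
Conditions: neat, 190–200 °C, Ar
Reagents that add atoms: none
Why: Aromatic Claisen rearrangement ([3,3]-sigmatropic shift) moves the allyl group to C2, the only unsubstituted position ortho to the ether oxygen (C4 carries OMe), and the dienone tautomerises to the phenol.

Step 7
Reactants: 10 2-allyl-3-hydroxy-4-methoxybenzaldehyde
Product: 11 2-allyl-4-methoxy-3-(methoxymethoxy)benzaldehyde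
Conditions: MOMCl, i-Pr2NEt, CH2Cl2, 0 °C → rt
Reagents that add atoms: chloromethyl methyl ether (MOMCl), COCCl
Why: MOM protection of the hindered phenol (O-alkylation) masks it for the esterification and is removed together with the ring A MOM groups at the end.

Step 8
Reactants: 11 2-allyl-4-methoxy-3-(methoxymethoxy)benzaldehyde
Product: 12 4-methoxy-3-(methoxymethoxy)-2-(3-methylbut-2-en-1-yl)benzaldehyde
Conditions: second-generation Grubbs catalyst RuCl2(PCy3)(H2IMes)(=CHPh) (3 mol %), 2-methylbut-2-ene (excess), CH2Cl2, 40 °C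
Reagents that add atoms: 2-methylbut-2-ene, CC=C(C)C
Why: Olefin cross-metathesis of the terminal allyl group with excess 2-methylbut-2-ene transfers an isopropylidene unit and stops at the trisubstituted prenyl alkene, which is a poor metathesis substrate, while the aldehyde and MOM ether are tolerated.

Step 9
Reactants: 12 4-methoxy-3-(methoxymethoxy)-2-(3-methylbut-2-en-1-yl)benzaldehyde
Product: 14 (E)-3-[4-methoxy-3-(methoxymethoxy)-2-(3-methylbut-2-en-1-yl)phenyl]prop-2-enoic acid, via arylidenemalonic acid 13 (not isolated)
Conditions: malonic acid, pyridine, piperidine (cat.), 90 °C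
Reagents that add atoms: malonic acid, OC(=O)CC(=O)O
Why: Knoevenagel–Doebner condensation: the amine-catalysed condensation with malonic acid is followed by decarboxylation in hot pyridine, which gives the thermodynamically favoured (E)-cinnamic acid.

Step 10
Reactants: 14 (E)-3-[4-methoxy-3-(methoxymethoxy)-2-(3-methylbut-2-en-1-yl)phenyl]prop-2-enoic acid; 6 3,5-bis(methoxymethoxy)-4-(3-methylbut-2-en-1-yl)phenol
Product: 15 3,5-bis(methoxymethoxy)-4-(3-methylbut-2-en-1-yl)phenyl (E)-3-[4-methoxy-3-(methoxymethoxy)-2-(3-methylbut-2-en-1-yl)phenyl]prop-2-enoate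
Conditions: EDC·HCl, DMAP (cat.), CH2Cl2, 0 °C → rt
Reagents that add atoms: none
Why: Steglich esterification through the O-acylisourea and the acylpyridinium ion joins the two halves at the only free hydroxyl of 6, which is the oxygen that becomes O1.

Step 11
Reactants: 15 3,5-bis(methoxymethoxy)-4-(3-methylbut-2-en-1-yl)phenyl (E)-3-[4-methoxy-3-(methoxymethoxy)-2-(3-methylbut-2-en-1-yl)phenyl]prop-2-enoate
Product: 17 (2S)-5,7-bis(methoxymethoxy)-2-[4-methoxy-3-(methoxymethoxy)-2-(3-methylbut-2-en-1-yl)phenyl]-6-(3-methylbut-2-en-1-yl)-2,3-dihydro-4H-chromen-4-one, via 2'-hydroxychalcone 16 (not isolated)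
Conditions: hν (310 nm LEDs, FEP flow coil), degassed PhMe (0.01 M), 15 °C; then, lamp off, 9-amino-9-deoxy-epi-quinidine- or 9-amino-9-deoxy-epi-quinine-derived 3,5-bis(trifluoromethyl)phenylthiourea (10 mol %; the pseudoenantiomer that delivers 2S), PhMe, −20 → 0 °C; filtration through SiO2
Reagents that add atoms: none
Why: Proposed new method: light absorbed by the aryl ester should break the O1–C(=O) bond homolytically, and the caged aryloxyl/cinnamoyl radical pair should recombine at a ring carbon ortho to O1 and tautomerise to the 2'-hydroxychalcone 16 (photo-Fries rearrangement, C4–C4a bond), which the thiourea then cyclises in the dark by oxa-Michael addition of O1 to C2 (ring C closes 6-endo-trig, O1–C2 bond). The one-flask pairing and its use on a 6'-alkoxy chalcone are new; the closest known reaction types are the photo-Fries rearrangement of aryl cinnamates to 2'-hydroxychalcones and the cinchona-thiourea-catalysed enantioselective cyclisation of 2'-hydroxychalcones (and their 3-carboxylate-activated analogues) to flavanones. The C2 stereocentre is catalyst-controlled: the thiourea hydrogen-bonds the enone carbonyl while the quinuclidine nitrogen acts as general base on the 2'-OH, so that the chosen pseudoenantiomer should deliver O1 to the Si face of the β-carbon, which corresponds to 2S. Regioselectivity comes from the substrate: the two carbons ortho to O1 are equivalent, the para carbon is blocked by the prenyl group, and once the acyl group has moved, O1 is the only free oxygen ortho to the ketone (O5 and O7 carry MOM), so only the 6-prenyl chromanone can form. The uncatalysed ring closure of the hydrogen-bonded chalcone should be slow in toluene, which leaves the cyclisation to the catalyst, and the mixture is filtered through silica before the reversible oxa-Michael addition can erode the enantiomeric purity.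

Step 12
Reactants: 17 (2S)-5,7-bis(methoxymethoxy)-2-[4-methoxy-3-(methoxymethoxy)-2-(3-methylbut-2-en-1-yl)phenyl]-6-(3-methylbut-2-en-1-yl)-2,3-dihydro-4H-chromen-4-one
Product: 18 (2S)-5,7-dihydroxy-2-[3-hydroxy-4-methoxy-2-(3-methylbut-2-en-1-yl)phenyl]-6-(3-methylbut-2-en-1-yl)-2,3-dihydro-4H-chromen-4-one (CNP0306216.1)
Conditions: 3 M aq. HCl, MeOH, 40 °C
Reagents that add atoms: none
Why: Acid-catalysed acetal exchange with methanol (MOM cleavage) frees the three phenols without touching the aryl methyl ether, and C2 should keep its configuration because ring opening to the chalcone, the racemisation pathway of flavanones, needs base.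

**Compound list**

1 | phloroglucinol (benzene-1,3,5-triol) | Oc1cc(O)cc(O)c1 | starting material
2 | 3,5-bis(methoxymethoxy)phenol | COCOc1cc(O)cc(OCOC)c1 | intermediate
3 | [3,5-bis(methoxymethoxy)phenoxy]triisopropylsilane | COCOc1cc(O[Si](C(C)C)(C(C)C)C(C)C)cc(OCOC)c1 | intermediate
4 | {2,6-bis(methoxymethoxy)-4-[(triisopropylsilyl)oxy]phenyl}lithium (aryllithium, formed in situ) | COCOc1cc(O[Si](C(C)C)(C(C)C)C(C)C)cc(OCOC)c1[Li] | intermediate
5 | [3,5-bis(methoxymethoxy)-4-(3-methylbut-2-en-1-yl)phenoxy]triisopropylsilane | COCOc1cc(O[Si](C(C)C)(C(C)C)C(C)C)cc(OCOC)c1CC=C(C)C | intermediate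
6 | 3,5-bis(methoxymethoxy)-4-(3-methylbut-2-en-1-yl)phenol | COCOc1cc(O)cc(OCOC)c1CC=C(C)C | intermediate
7 | isovanillin (3-hydroxy-4-methoxybenzaldehyde) | COc1ccc(C=O)cc1O | starting material
8 | 3-(allyloxy)-4-methoxybenzaldehyde | COc1ccc(C=O)cc1OCC=C | intermediate
9 | 2-allyl-4-methoxy-3-oxocyclohexa-4,6-diene-1-carbaldehyde (ortho-dienone, formed in situ; C2 is sp3 with H and allyl, C3 is the ring ketone) | COC1=CC=C(C=O)C(CC=C)C1=O | intermediate
10 | 2-allyl-3-hydroxy-4-methoxybenzaldehyde | COc1ccc(C=O)c(CC=C)c1O | intermediate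
11 | 2-allyl-4-methoxy-3-(methoxymethoxy)benzaldehyde | COCOc1c(OC)ccc(C=O)c1CC=C | intermediate
12 | 4-methoxy-3-(methoxymethoxy)-2-(3-methylbut-2-en-1-yl)benzaldehyde | COCOc1c(OC)ccc(C=O)c1CC=C(C)C | intermediate
13 | 2-{[4-methoxy-3-(methoxymethoxy)-2-(3-methylbut-2-en-1-yl)phenyl]methylidene}propanedioic acid (arylidenemalonic acid, formed in situ) | COCOc1c(OC)ccc(C=C(C(=O)O)C(=O)O)c1CC=C(C)C | intermediate
14 | (E)-3-[4-methoxy-3-(methoxymethoxy)-2-(3-methylbut-2-en-1-yl)phenyl]prop-2-enoic acid | COCOc1c(OC)ccc(/C=C/C(=O)O)c1CC=C(C)C | intermediate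
15 | 3,5-bis(methoxymethoxy)-4-(3-methylbut-2-en-1-yl)phenyl (E)-3-[4-methoxy-3-(methoxymethoxy)-2-(3-methylbut-2-en-1-yl)phenyl]prop-2-enoate | COCOc1c(OC)ccc(/C=C/C(=O)Oc2cc(OCOC)c(CC=C(C)C)c(OCOC)c2)c1CC=C(C)C | intermediate
16 | (E)-1-[6-hydroxy-2,4-bis(methoxymethoxy)-3-(3-methylbut-2-en-1-yl)phenyl]-3-[4-methoxy-3-(methoxymethoxy)-2-(3-methylbut-2-en-1-yl)phenyl]prop-2-en-1-one (2'-hydroxychalcone, formed in situ) | COCOc1c(OC)ccc(/C=C/C(=O)c2c(O)cc(OCOC)c(CC=C(C)C)c2OCOC)c1CC=C(C)C | intermediate
17 | (2S)-5,7-bis(methoxymethoxy)-2-[4-methoxy-3-(methoxymethoxy)-2-(3-methylbut-2-en-1-yl)phenyl]-6-(3-methylbut-2-en-1-yl)-2,3-dihydro-4H-chromen-4-one | COCOc1c(OC)ccc([C@@H]2CC(=O)c3c(OCOC)c(CC=C(C)C)c(OCOC)cc3O2)c1CC=C(C)C | intermediate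
18 | (2S)-5,7-dihydroxy-2-[3-hydroxy-4-methoxy-2-(3-methylbut-2-en-1-yl)phenyl]-6-(3-methylbut-2-en-1-yl)-2,3-dihydro-4H-chromen-4-one (CNP0306216.1) | COc1ccc([C@@H]2CC(=O)c3c(cc(O)c(CC=C(C)C)c3O)O2)c(CC=C(C)C)c1O | target

**Step count and risks**

Total steps: 12. Longest linear sequence: 8 steps (steps 5–12, from isovanillin 7).

Steps most likely to fail:

1. Step 11 (Proposed new method). Three processes may go wrong:
   - facial discrimination by the catalyst may be insufficient on the hindered 6'-alkoxy chalcone;
   - E/Z scrambling of the enone under irradiation may feed the catalyst the wrong alkene geometry, and reversible oxa-Michael addition may erode the enantiomeric purity;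
   - cage recombination in the photo-Fries stage may be inefficient, because E/Z isomerisation of the cinnamate drains the excited state.

   The fallback uses known chemistry, sets out from 15 and comes back at 17. Ester 15 is irradiated as above and chalcone 16 is isolated. Heating 16 with NaOAc in EtOH (thermal oxa-Michael cyclisation) should give racemic 5,7-bis(methoxymethoxy)-2-[4-methoxy-3-(methoxymethoxy)-2-(3-methylbut-2-en-1-yl)phenyl]-6-(3-methylbut-2-en-1-yl)-2,3-dihydro-4H-chromen-4-one F1. The racemate is then resolved kinetically by asymmetric transfer hydrogenation with RuCl(p-cymene)[(R,R)-TsDPEN] in HCO2H/Et3N, stopped near half conversion. By analogy with aryl alkyl ketones, this catalyst should reduce the (2R)-ketone to the cis alcohol (2R,4R)-5,7-bis(methoxymethoxy)-2-[4-methoxy-3-(methoxymethoxy)-2-(3-methylbut-2-en-1-yl)phenyl]-6-(3-methylbut-2-en-1-yl)-3,4-dihydro-2H-chromen-4-ol F2 and leave (2S)-ketone 17, which is separated by chromatography. The prenyl alkenes are not touched by transfer hydrogenation.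

2. Step 12. Under protic acid a prenyl group may cyclise onto a freshly freed neighbouring phenol (chroman formation), or the alkene may be hydrated. The fallback sets out from 17 and comes back at 18, and replaces protic cleavage by trans-protection. Et3SiOTf with 2,2'-bipyridyl in CH2Cl2 at 0 °C should convert the three aryl MOM ethers directly into silyl ethers, giving (2S)-2-[4-methoxy-2-(3-methylbut-2-en-1-yl)-3-(triethylsilyloxy)phenyl]-6-(3-methylbut-2-en-1-yl)-5,7-bis(triethylsilyloxy)-2,3-dihydro-4H-chromen-4-one F3. Buffered HF·pyridine in THF at 0 °C then removes the silyl groups to give 18 without strong acid or base.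

3. Step 3. The hindered aryllithium may attack prenyl bromide in the SN2' sense (reverse-prenyl product), may undergo lithium–bromine exchange, or may not form completely. The fallback sets out from 1 and comes back at 5, and avoids the metalation. Phloroglucinol 1 is C-prenylated with prenyl bromide in aqueous KOH to 2-(3-methylbut-2-en-1-yl)benzene-1,3,5-triol F4. TIPSCl/imidazole at −20 °C should silylate the one hydroxyl that lies between two ring CH groups (the other two are shielded by the prenyl group), giving 2-(3-methylbut-2-en-1-yl)-5-[(triisopropylsilyl)oxy]benzene-1,3-diol F5. MOMCl/i-Pr2NEt then gives 5.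

**Further compounds**

F1 | step 11 | racemic 5,7-bis(methoxymethoxy)-2-[4-methoxy-3-(methoxymethoxy)-2-(3-methylbut-2-en-1-yl)phenyl]-6-(3-methylbut-2-en-1-yl)-2,3-dihydro-4H-chromen-4-one | COCOc1c(OC)ccc(C2CC(=O)c3c(OCOC)c(CC=C(C)C)c(OCOC)cc3O2)c1CC=C(C)C
F2 | step 11 | (2R,4R)-5,7-bis(methoxymethoxy)-2-[4-methoxy-3-(methoxymethoxy)-2-(3-methylbut-2-en-1-yl)phenyl]-6-(3-methylbut-2-en-1-yl)-3,4-dihydro-2H-chromen-4-ol | COCOc1c(OC)ccc([C@H]2C[C@@H](O)c3c(OCOC)c(CC=C(C)C)c(OCOC)cc3O2)c1CC=C(C)C
F3 | step 12 | (2S)-2-[4-methoxy-2-(3-methylbut-2-en-1-yl)-3-(triethylsilyloxy)phenyl]-6-(3-methylbut-2-en-1-yl)-5,7-bis(triethylsilyloxy)-2,3-dihydro-4H-chromen-4-one | COc1ccc([C@@H]2CC(=O)c3c(cc(O[Si](CC)(CC)CC)c(CC=C(C)C)c3O[Si](CC)(CC)CC)O2)c(CC=C(C)C)c1O[Si](CC)(CC)CC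
F4 | step 3 | 2-(3-methylbut-2-en-1-yl)benzene-1,3,5-triol | CC(C)=CCc1c(O)cc(O)cc1O
F5 | step 3 | 2-(3-methylbut-2-en-1-yl)-5-[(triisopropylsilyl)oxy]benzene-1,3-diol | CC(C)=CCc1c(O)cc(O[Si](C(C)C)(C(C)C)C(C)C)cc1O
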